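**Retrosynthetic overview**

1. The (CH2)14 tether is traced back to an aryl enone, Ar–C(=O)–CH=CH–(CH2)11–Ar'. One acid-promoted hydrogenation turns it into the target (C=C saturation, benzylic C=O hydrogenolysis, loss of three O-benzyl groups).
2. Key disconnection: C2–C3 of the tether, made by a directed aldol addition of the lithium enolate of 3,5-bis(benzyloxy)acetophenone to 12-[3-(benzyloxy)-5-methoxyphenyl]dodecanal, then dehydration.
3. Aldehyde fragment: Wittig disconnection (ArCH=CH) to 3,5-dimethoxybenzaldehyde and the phosphonium salt of 11-bromoundecan-1-ol. Hydrogenation, thiolate mono-O-demethylation (this differentiates the two oxygens), O-benzylation and oxidation follow.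
4. Ketone fragment: O-benzylation of 3,5-dihydroxyacetophenone.
5. Rings: none is formed; both benzene rings are bought intact.

Assumption: the target has no stereocentre and no stereogenic double bond, so the "single enantiomer" is simply the achiral constitution given. The alkene geometries and racemic carbinol centres that appear on the way are erased later.

**Route**

Step 1
Reactants: 1 11-bromoundecan-1-ol
Product: 2 (11-hydroxyundecyl)triphenylphosphonium bromide
Conditions: PPh3 (1.1 eq), MeCN, reflux, 48 h; trituration with Et2O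
Reagents that add atoms: triphenylphosphine, c1ccc(cc1)P(c1ccccc1)c1ccccc1
Why: SN2 quaternisation of PPh3 by an unhindered primary bromide (phosphonium salt formation) is a pure addition with no co-product, and the free hydroxyl is inert.

Step 2
Reactants: 2 (11-hydroxyundecyl)triphenylphosphonium bromide; 3 3,5-dimethoxybenzaldehyde
Product: 6 (Z)-12-(3,5-dimethoxyphenyl)dodec-11-en-1-ol, via ylide sodium alkoxide 4 (not isolated), via alkene sodium alkoxide 5 (not isolated)
Conditions: 2 (1.2 eq), NaHMDS (2.4 eq), THF, 0 °C, 30 min; then 3, 0 °C → rt; 1 M HCl work-up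
Reagents that add atoms: none
Why: Wittig olefination of a non-enolisable aromatic aldehyde with a non-stabilised ylide (the second equivalent of base covers the OH) gives mainly the Z-alkene; the geometry and any E isomer are irrelevant because step 3 removes the double bond.

Step 3
Reactants: 6 (Z)-12-(3,5-dimethoxyphenyl)dodec-11-en-1-ol
Product: 7 12-(3,5-dimethoxyphenyl)dodecan-1-ol
Conditions: H2 (1 atm), 10% Pd/C, EtOAc, rt
Reagents that add atoms: none
Why: Catalytic hydrogenation of a styrene-type alkene is fast and clean, and aryl methyl ethers and the primary alcohol are untouched.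

Step 4
Reactants: 7 12-(3,5-dimethoxyphenyl)dodecan-1-ol
Product: 9 3-(12-hydroxydodecyl)-5-methoxyphenol, via sodium phenoxide 8 (not isolated)
Conditions: NaSEt (3 eq), DMF, 150 °C, 3 h; 1 M HCl work-up
Reagents that add atoms: none
Why: Thiolate SN2 O-demethylation of a 5-alkylresorcinol dimethyl ether stops after one methyl, because the phenoxide formed deactivates the remaining OMe toward a second attack.

Step 5
Reactants: 9 3-(12-hydroxydodecyl)-5-methoxyphenol
Product: 10 12-[3-(benzyloxy)-5-methoxyphenyl]dodecan-1-ol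
Conditions: BnBr (1.05 eq), K2CO3 (2 eq), acetone, reflux
Reagents that add atoms: benzyl bromide, BrCc1ccccc1
Why: Williamson etherification is selective for the phenol, since K2CO3 deprotonates ArOH (pKa about 10) but not the aliphatic alcohol.

Step 6
Reactants: 10 12-[3-(benzyloxy)-5-methoxyphenyl]dodecan-1-ol
Product: 11 12-[3-(benzyloxy)-5-methoxyphenyl]dodecanal
Conditions: Dess–Martin periodinane (1.2 eq), CH2Cl2, 0 °C → rt
Reagents that add atoms: none
Why: Dess–Martin oxidation takes a primary alcohol to the aldehyde without over-oxidation and leaves the electron-rich aryl ethers alone; the aldehyde is used promptly.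

Step 7
Reactants: 12 1-(3,5-dihydroxyphenyl)ethan-1-one
Product: 13 1-[3,5-bis(benzyloxy)phenyl]ethan-1-one
Conditions: BnBr (2.2 eq), K2CO3 (3 eq), acetone, reflux
Reagents that add atoms: benzyl bromide, BrCc1ccccc1
Why: Double Williamson O-benzylation of the two phenols proceeds cleanly, because carbonate is too weak to enolise and C-alkylate the methyl ketone.

Step 8
Reactants: 13 1-[3,5-bis(benzyloxy)phenyl]ethan-1-one; 11 12-[3-(benzyloxy)-5-methoxyphenyl]dodecanal
Product: 16 (3RS)-1-[3,5-bis(benzyloxy)phenyl]-14-[3-(benzyloxy)-5-methoxyphenyl]-3-hydroxytetradecan-1-one, via lithium enolate 14 (not isolated), via lithium aldolate 15 (not isolated)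
Conditions: LDA (1.05 eq), THF, −78 °C, 45 min; then 11 (0.9 eq), −78 °C, 1 h; AcOH quench at −78 °C
Reagents that add atoms: none
Why: Directed crossed aldol addition: the ketone has a single enolisable site and is fully converted to its lithium enolate before the aldehyde is added, which suppresses aldehyde self-condensation; the new carbinol centre is racemic and is destroyed in step 9.

Step 9
Reactants: 16 (3RS)-1-[3,5-bis(benzyloxy)phenyl]-14-[3-(benzyloxy)-5-methoxyphenyl]-3-hydroxytetradecan-1-one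
Product: 18 (E)-1-[3,5-bis(benzyloxy)phenyl]-14-[3-(benzyloxy)-5-methoxyphenyl]tetradec-2-en-1-one, via β-mesyloxy ketone 17 (not isolated)
Conditions: MsCl (1.5 eq), Et3N (4 eq), CH2Cl2, 0 °C → rt
Reagents that add atoms: none
Why: Mesylation followed by E1cB elimination of the β-mesyloxy ketone gives the conjugated, thermodynamically preferred E-enone; its geometry is erased in step 10.

Step 10
Reactants: 18 (E)-1-[3,5-bis(benzyloxy)phenyl]-14-[3-(benzyloxy)-5-methoxyphenyl]tetradec-2-en-1-one
Product: 21 5-[14-(3-hydroxy-5-methoxyphenyl)tetradecyl]benzene-1,3-diol, via saturated triphenol ketone 19 (not isolated), via benzylic carbinol 20 (not isolated)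
Conditions: H2 (4 atm), 10% Pd/C, EtOAc–AcOH (1:1), cat. HClO4, rt → 45 °C
Reagents that add atoms: none
Why: Catalytic hydrogenation/hydrogenolysis saturates the C=C, cleaves the three aryl benzyl ethers, and under acid reduces the aryl ketone through its benzylic carbinol to CH2; the aryl methyl ether and the arene rings survive, and no stereocentre remains.

**Compound list**

1 | 11-bromoundecan-1-ol | OCCCCCCCCCCCBr | starting material
2 | (11-hydroxyundecyl)triphenylphosphonium bromide | OCCCCCCCCCCC[P+](c1ccccc1)(c1ccccc1)c1ccccc1.[Br-] | intermediate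
3 | 3,5-dimethoxybenzaldehyde | COc1cc(C=O)cc(OC)c1 | starting material
4 | sodium 11-(triphenyl-λ5-phosphanylidene)undecan-1-olate (ylide sodium alkoxide) | [Na+].[O-]CCCCCCCCCCC=P(c1ccccc1)(c1ccccc1)c1ccccc1 | intermediate (not isolated)
5 | sodium (Z)-12-(3,5-dimethoxyphenyl)dodec-11-en-1-olate | [Na+].[O-]CCCCCCCCCC/C=C\c1cc(OC)cc(OC)c1 | intermediate (not isolated)
6 | (Z)-12-(3,5-dimethoxyphenyl)dodec-11-en-1-ol (major isomer; minor E isomer carried along) | OCCCCCCCCCC/C=C\c1cc(OC)cc(OC)c1 | intermediate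
7 | 12-(3,5-dimethoxyphenyl)dodecan-1-ol | OCCCCCCCCCCCCc1cc(OC)cc(OC)c1 | intermediate
8 | sodium 3-(12-hydroxydodecyl)-5-methoxyphenolate | [Na+].[O-]c1cc(OC)cc(CCCCCCCCCCCCO)c1 | intermediate (not isolated)
9 | 3-(12-hydroxydodecyl)-5-methoxyphenol | COc1cc(O)cc(CCCCCCCCCCCCO)c1 | intermediate
10 | 12-[3-(benzyloxy)-5-methoxyphenyl]dodecan-1-ol | COc1cc(OCc2ccccc2)cc(CCCCCCCCCCCCO)c1 | intermediate
11 | 12-[3-(benzyloxy)-5-methoxyphenyl]dodecanal | COc1cc(OCc2ccccc2)cc(CCCCCCCCCCCC=O)c1 | intermediate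
12 | 1-(3,5-dihydroxyphenyl)ethan-1-one | CC(=O)c1cc(O)cc(O)c1 | starting material
13 | 1-[3,5-bis(benzyloxy)phenyl]ethan-1-one | CC(=O)c1cc(OCc2ccccc2)cc(OCc2ccccc2)c1 | intermediate
14 | lithium 1-[3,5-bis(benzyloxy)phenyl]ethen-1-olate | [Li+].C=C([O-])c1cc(OCc2ccccc2)cc(OCc2ccccc2)c1 | intermediate (not isolated)
15 | lithium (3RS)-1-[3,5-bis(benzyloxy)phenyl]-14-[3-(benzyloxy)-5-methoxyphenyl]-1-oxotetradecan-3-olate | [Li+].[O-]C(CC(=O)c1cc(OCc2ccccc2)cc(OCc2ccccc2)c1)CCCCCCCCCCCc1cc(OC)cc(OCc2ccccc2)c1 | intermediate (not isolated)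
16 | (3RS)-1-[3,5-bis(benzyloxy)phenyl]-14-[3-(benzyloxy)-5-methoxyphenyl]-3-hydroxytetradecan-1-one (racemic) | OC(CC(=O)c1cc(OCc2ccccc2)cc(OCc2ccccc2)c1)CCCCCCCCCCCc1cc(OC)cc(OCc2ccccc2)c1 | intermediate
17 | (3RS)-1-[3,5-bis(benzyloxy)phenyl]-14-[3-(benzyloxy)-5-methoxyphenyl]-1-oxotetradecan-3-yl methanesulfonate (racemic) | CS(=O)(=O)OC(CC(=O)c1cc(OCc2ccccc2)cc(OCc2ccccc2)c1)CCCCCCCCCCCc1cc(OC)cc(OCc2ccccc2)c1 | intermediate (not isolated)
18 | (E)-1-[3,5-bis(benzyloxy)phenyl]-14-[3-(benzyloxy)-5-methoxyphenyl]tetradec-2-en-1-one | O=C(/C=C/CCCCCCCCCCCc1cc(OC)cc(OCc2ccccc2)c1)c1cc(OCc2ccccc2)cc(OCc2ccccc2)c1 | intermediate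
19 | 1-(3,5-dihydroxyphenyl)-14-(3-hydroxy-5-methoxyphenyl)tetradecan-1-one | O=C(CCCCCCCCCCCCCc1cc(OC)cc(O)c1)c1cc(O)cc(O)c1 | intermediate (not isolated)
20 | 5-[(1RS)-1-hydroxy-14-(3-hydroxy-5-methoxyphenyl)tetradecyl]benzene-1,3-diol (racemic) | OC(CCCCCCCCCCCCCc1cc(OC)cc(O)c1)c1cc(O)cc(O)c1 | intermediate (not isolated)
21 | 5-[14-(3-hydroxy-5-methoxyphenyl)tetradecyl]benzene-1,3-diol (achiral) | COc1cc(O)cc(CCCCCCCCCCCCCCc2cc(O)cc(O)c2)c1 | target

**Summary**

Total step count: 10.
Longest linear sequence: 9 steps (steps 1–6, then 8–10); step 7 is a one-step side branch.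

Steps most likely to fail (step 10 is the riskiest, then step 8, then step 4):

Step 4 (mono-demethylation may give some diol or leave dimethyl ether). The fallback sets out from 2 and comes back to the route at 10; it installs the benzyl/methyl pattern before the chain is attached. Commercial 3-hydroxy-5-methoxybenzaldehyde F1 is benzylated (BnBr, K2CO3, DMF) to 3-(benzyloxy)-5-methoxybenzaldehyde F2. Ylide 4, made from 2 exactly as in step 2, is condensed with F2 to give sodium (Z)-12-[3-(benzyloxy)-5-methoxyphenyl]dodec-11-en-1-olate F3, which acid work-up converts to (Z)-12-[3-(benzyloxy)-5-methoxyphenyl]dodec-11-en-1-ol F4. The alkene alone is then hydrogenated over Ph2S-poisoned Pd/C (H2, 1 atm, EtOAc), which spares the aryl benzyl ether, giving 10.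

Step 8 (lithium enolate may enolise the aldehyde, or the aldol may revert or over-react). The fallback sets out from 13 and comes back at 16; it replaces the basic enolate by a Lewis-acid-mediated Mukaiyama aldol. Ketone 13 is converted with TMSOTf/Et3N (CH2Cl2, 0 °C) into {1-[3,5-bis(benzyloxy)phenyl]ethenyl}oxy(trimethyl)silane F5. F5 is added to aldehyde 11 with BF3·OEt2 in CH2Cl2 at −78 °C, and aqueous work-up gives 16.

Step 10 (hydrogenolysis of the aryl ketone may stall at ketone 19 or carbinol 20, since the meta-oxygenated ring gives little benzylic activation). The fallback sets out from 18 and comes back at 21; it removes the carbonyl by Wolff–Kishner reduction before deprotection. The C=C of 18 alone is hydrogenated over Ph2S-poisoned Pd/C (H2, 1 atm, EtOAc) to 1-[3,5-bis(benzyloxy)phenyl]-14-[3-(benzyloxy)-5-methoxyphenyl]tetradecan-1-one F6. Huang-Minlon conditions (N2H4·H2O, KOH, diethylene glycol, 130 → 200 °C) take F6 through 1-[3,5-bis(benzyloxy)phenyl]-14-[3-(benzyloxy)-5-methoxyphenyl]tetradecan-1-one hydrazone F7 to 1,3-bis(benzyloxy)-5-{14-[3-(benzyloxy)-5-methoxyphenyl]tetradecyl}benzene F8. Neutral hydrogenolysis of F8 (H2, Pd/C, EtOAc–EtOH) gives 21.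

**Further compounds**

F1 | step 4 | 3-hydroxy-5-methoxybenzaldehyde | COc1cc(O)cc(C=O)c1
F2 | step 4 | 3-(benzyloxy)-5-methoxybenzaldehyde | COc1cc(OCc2ccccc2)cc(C=O)c1
F3 | step 4 | sodium (Z)-12-[3-(benzyloxy)-5-methoxyphenyl]dodec-11-en-1-olate | [Na+].[O-]CCCCCCCCCC/C=C\c1cc(OC)cc(OCc2ccccc2)c1
F4 | step 4 | (Z)-12-[3-(benzyloxy)-5-methoxyphenyl]dodec-11-en-1-ol | OCCCCCCCCCC/C=C\c1cc(OC)cc(OCc2ccccc2)c1
F5 | step 8 | {1-[3,5-bis(benzyloxy)phenyl]ethenyl}oxy(trimethyl)silane | C=C(O[Si](C)(C)C)c1cc(OCc2ccccc2)cc(OCc2ccccc2)c1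
F6 | step 10 | 1-[3,5-bis(benzyloxy)phenyl]-14-[3-(benzyloxy)-5-methoxyphenyl]tetradecan-1-one | O=C(CCCCCCCCCCCCCc1cc(OC)cc(OCc2ccccc2)c1)c1cc(OCc2ccccc2)cc(OCc2ccccc2)c1
F7 | step 10 | 1-[3,5-bis(benzyloxy)phenyl]-14-[3-(benzyloxy)-5-methoxyphenyl]tetradecan-1-one hydrazone | NN=C(CCCCCCCCCCCCCc1cc(OC)cc(OCc2ccccc2)c1)c1cc(OCc2ccccc2)cc(OCc2ccccc2)c1
F8 | step 10 | 1,3-bis(benzyloxy)-5-{14-[3-(benzyloxy)-5-methoxyphenyl]tetradecyl}benzene | COc1cc(OCc2ccccc2)cc(CCCCCCCCCCCCCCc2cc(OCc3ccccc3)cc(OCc3ccccc3)c2)c1
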